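I start with an easy step: setting down what the flasks hold and what has been read.

| setting | gamma | zeta | flask |
|---|---|---|---|
| substrate | 0.020 M | 0.020 M | 0.020 M |
| solid reagent | 0.022 M | 0.044 M | 0.0220 M |
| initiator | 1.8 mM | 1.8 mM | 1.8 mM |
| remark | the very flask that is asked about, followed so far | run made earlier |  |
| time |  |  | 10 d |

| run | time / d | target / % |
|---|---|---|
| gamma | 0.333 | 1.1 |
| gamma | 0.500 | 0 |
| gamma | 0.833 | 1.2 |
| gamma | 1.04 | 1.7 |
| gamma | 1.67 | 1.9 |
| gamma | 2.50 | 2.1 |
| gamma | 4.00 | 3.2 |
| zeta | 0.833 | 0.9 |
| zeta | 1.25 | 1.4 |
| zeta | 1.67 | 1.3 |
| zeta | 3.00 | 3.6 |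
| zeta | 4.00 | 3.0 |
| zeta | 6.00 | 3.5 |
| zeta | 10.0 | 4.6 |

(scatter of a reading: 0.5 percentage points)

1. target at 10 d, in percent of the substrate charged
2. concentration of partner in solution at 10 d, in percent of saturation

- percent here means substrate units held: one side product counts as two
- solid reagent is a solid; its amount is given per volume of the solution
- on the list of suspects stand: solid reagent <-> partner; partner + first chain carrier <-> target + second chain carrier; initiator -> 2 initiating radical; 2 second chain carrier -> ended chains; substrate + target -> side product; substrate + second chain carrier -> by-product + first chain carrier; substrate + initiating radical -> capped initiator + first chain carrier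
- at the start none of the solid reagent is in solution

In the gamma flask target reads 1.7% at 1.04 d, a gain g of 0.0163 d⁻¹ of the charge, and the zeta flask, with twice the solid reagent, reads about the same. Holding g on from gamma's last reading, 3.2%, gives my bound above, 13.0%; that last reading is my bound below.

To tighten this I freeze something. The gain slows, and substrate + target → side product is a suspect, so I suppose target is eaten about as fast as it is made, a steady state. If the making also stays about even, the holding product Q, target concentration times substrate concentration, stays nearly constant. Each target made and eaten costs two substrate units, so I reckon gamma holds 87.0% of its substrate at 4.00 d, which gives Q = 1.11 × 10⁻⁵ M^2. At 10 d I reckon 67.3% left, so target comes to about 4.13%. Other steps also take substrate, so I call this the low edge; the high edge is zeta's 4.6% plus twice the scatter of 0.5 percentage points. I expect partner near zero, used as it dissolves.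

The forecast gives 4.7%, inside my bracket and above my figure, with partner at 97% of saturation: “Partner should sit at or near saturation”.

The flask gives target 4.66% and partner at 0% of saturation, which is 1.55 × 10⁻⁹ M.

    solid reagent ⇌ partner, rate k1*(cs1 - [partner]) while solid is left; crystals form when [partner] > cs1 (solubility = 1.20 mM, k = 3.50 × 10⁻⁶ s⁻¹)
    partner + first chain carrier ⇌ target + second chain carrier (K = 0.360, k = 13000 M⁻¹ s⁻¹)
    initiator → 2 initiating radical (k = 9.70 × 10⁻⁷ s⁻¹)
    2 second chain carrier → ended chains (k = 5.00 × 10⁶ M⁻¹ s⁻¹)
    substrate + target → side product (k = 3.30 × 10⁻⁴ M⁻¹ s⁻¹)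
    substrate + second chain carrier → by-product + first chain carrier (k = 330 M⁻¹ s⁻¹)
    substrate + initiating radical → capped initiator + first chain carrier (k = 7000 M⁻¹ s⁻¹)

Q in the flask is 1.08 × 10⁻⁵ M^2 at 5.00 d and 1.09 × 10⁻⁵ M^2 at 10.0 d, close to my value, while substrate stands at 58%, less than my 67.3%. The flask is not at rest: at 100 d substrate is 0%, target 33.5%, side product 66.5% and partner 0.00120 M, so Q stands nearly still from 5.00 d to 10.0 d and not out to that end.

With 0.050 M of substrate and the other charges as before, I keep Q and the making per litre, so g shrinks with the charge, I reckon 86.9% of the substrate stays, and Q gives 0.512% target. That flask gives 0.610%.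

(Readings and results come from a simulation with constants of no real substance, noise included.)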